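**Retrosynthetic overview**

- Drimane numbering is used: ring A = C1–C5 and C10, ring B = C5–C10, C11 = the benzylic carbon. β-Damascone (1) already holds ring A, C6 as a ketone, C7, C8 and the C8 methyl, and its two enone β-carbons, C8 and C10, flank the one missing ring-B atom, C9.
- C9 and C11 arrive together as the CH3–C=O unit of an aryl methyl ketone, made in three steps from methyl 3-bromo-4-hydroxy-5-methoxybenzoate (2). Disconnections: C8–C9 and C9–C10, a [5+1] double conjugate addition that closes ring B onto the purchased ring A.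
- After the annulation the C11 oxygen is removed first, so that C9–H is no longer acidic. The C6 ketone is then used to introduce the C7=C8 double bond (which erases C8), the C6 oxygen is removed, and the phenols are freed.
- The phenols are carried as tert-butyldimethylsilyl ethers, because the annulation runs under strong acid with silyl enol ethers present and the last step must avoid acid.

Key step: step 5

Assumption: the (S)-configured oxazaborolidinium catalyst is taken to give the (3S)-adduct 8; if the sense of induction proves opposite, the enantiomeric catalyst is used and nothing else changes.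

**Route**

Step 1
Reactants: 2 methyl 3-bromo-4-hydroxy-5-methoxybenzoate
Product: 3 methyl 3-bromo-4,5-dihydroxybenzoate
Conditions: BBr3 (3 equiv), CH2Cl2, −78 °C → rt; then MeOH, rt
Reagents that add atoms: none
Why: Lewis-acid cleavage of the aryl methyl ether (bromide attacks the methyl group of the boron-bound ether) should free the catechol, and the methanol quench re-forms any methyl ester that was cleaved.

Step 2
Reactants: 3 methyl 3-bromo-4,5-dihydroxybenzoate
Product: 4 methyl 3-bromo-4,5-bis(tert-butyldimethylsilyloxy)benzoate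
Conditions: t-BuMe2SiCl (2.6 equiv), imidazole (5 equiv), DMF, rt → 40 °C
Reagents that add atoms: tert-butyldimethylsilyl chloride, CC(C)(C)[Si](C)(C)Cl
Why: Imidazole-promoted silylation of both phenols gives ethers that should withstand the acid of step 5 and the hydrogenation, enolate and hydride steps, and that fluoride removes at the end without acid.

Step 3
Reactants: 4 methyl 3-bromo-4,5-bis(tert-butyldimethylsilyloxy)benzoate
Product: 6 methyl 3-acetyl-4,5-bis(tert-butyldimethylsilyloxy)benzoate, via enol ether 5 (not isolated)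
Conditions: tributyl(1-ethoxyvinyl)stannane (1.3 equiv), PdCl2(PPh3)2 (5 mol %), toluene, 100 °C; then 1 M HCl, THF, rt
Reagents that add atoms: tributyl(1-ethoxyvinyl)stannane, CCCC[Sn](CCCC)(CCCC)C(=C)OCC; water, O
Why: Stille coupling of the aryl bromide with the acetyl-anion equivalent, followed by mild hydrolysis of the enol ether, should give the methyl ketone without touching the ester or the aryl silyl ethers.

Step 4
Reactants: 6 methyl 3-acetyl-4,5-bis(tert-butyldimethylsilyloxy)benzoate
Product: 7 methyl 3,4-bis(tert-butyldimethylsilyloxy)-5-[1-(trimethylsilyloxy)vinyl]benzoate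
Conditions: Me3SiOTf (1.3 equiv), Et3N (2 equiv), CH2Cl2, 0 °C; pentane trituration, used crude
Reagents that add atoms: trimethylsilyl triflate, C[Si](C)(C)OS(=O)(=O)C(F)(F)F
Why: Soft enolisation of an aryl methyl ketone, which has a single α-position, should give the silyl enol ether cleanly.

Step 5
Reactants: 7 methyl 3,4-bis(tert-butyldimethylsilyloxy)-5-[1-(trimethylsilyloxy)vinyl]benzoate (1.3 equiv); 1 β-damascone
Product: 10 methyl 3-{[(1S,2R,4aS,8aR)-2,5,5,8a-tetramethyl-4-oxodecahydronaphthalen-1-yl]carbonyl}-4,5-bis(tert-butyldimethylsilyloxy)benzoate, via Michael adduct 8 (not isolated), via bicyclic silyl enol ether 9 (not isolated)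
Conditions: (S)-3,3-diphenyl-1-(o-tolyl)tetrahydro-1H,3H-pyrrolo[1,2-c][1,3,2]oxazaborole (20 mol %) + HN(SO2CF3)2 (18 mol %), CH2Cl2, −78 → −40 °C; then HN(SO2CF3)2 (0.5 equiv), −40 → 0 °C; then 1 M HCl, THF, rt
Reagents that add atoms: none
Why: Proposed new method: the chiral boron Lewis acid binds the C6 carbonyl of 1 and enol ether 7 adds to the unhindered crotonyl carbon C8 (Mukaiyama–Michael addition, C8–C9 bond, silyl transfer to give dienol ether 8); triflimide then protonates 8 at C7, the silyl group and a proton are relayed between the two carbonyl oxygens (six-membered transfer of H9 to O6) so that a C9 enol ether faces an O-protonated enone with tertiary cation character at C10, and C9 attacks C10 (C9–C10 bond) to give 9, which is hydrolysed to 10. The closest known reactions are double Michael [5+1] annulations of divinyl ketones with active methylene compounds, enantioselective Mukaiyama–Michael additions to acyclic enones under chiral oxazaborolidinium catalysis, and acid-promoted Mukaiyama–Michael additions to β,β-disubstituted enones, whereas addition of a ketone enol ether to the twisted, tetrasubstituted C10 of a 2,6,6-trimethylcyclohexenyl ketone is without precedent. Ring B closes by a 6-endo-trig Michael addition in which C10, C5, C6 and C7 lie in the plane of the developing enol and C8 and C9 complete a half-chair. C8 is set by the catalyst (3S in 8, 2R in 10); C10 follows from C8 because the half-chair holds the C10 methyl pseudoaxial, so the C8 methyl must be equatorial and trans to it to avoid a 1,3-diaxial methyl pair; C9 should emerge with the aroyl group equatorial, since that places H8 in the plane of the Z enol ether (least allylic 1,3-strain) and is also the expected thermodynamic arrangement; C5 is set by protonation of 9 from the α face, anti to the axial C10 and C4 methyls, giving the trans fusion, and both C5 and C9 can drain to the stable epimer because each is α to a ketone. The step needs site selectivity for C8 over C10 in the first addition, which the twist and full substitution of the ring enone should secure, and it needs the second addition to outrun aldol closure, which the substrate secures because every aldol ring open to 8 is four-membered or would create a quaternary spiro centre at C5.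

Step 6
Reactants: 10 methyl 3-{[(1S,2R,4aS,8aR)-2,5,5,8a-tetramethyl-4-oxodecahydronaphthalen-1-yl]carbonyl}-4,5-bis(tert-butyldimethylsilyloxy)benzoate
Product: 11 methyl 3-{[(1S,2R,4aS,8aR)-2,5,5,8a-tetramethyl-4-oxodecahydronaphthalen-1-yl]methyl}-4,5-bis(tert-butyldimethylsilyloxy)benzoate
Conditions: H2 (4 atm), 10% Pd/C, AcOH–EtOAc (1:4), 40 °C
Reagents that add atoms: none
Why: Catalytic hydrogenolysis of an aryl ketone to the methylene group (through the benzylic alcohol, helped by the ortho oxygen donor and acetic acid) should leave the dialkyl C6 ketone, the ester and the silyl ethers alone, and it removes the acidity of C9–H before the C7=C8 double bond is made.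

Step 7
Reactants: 11 methyl 3-{[(1S,2R,4aS,8aR)-2,5,5,8a-tetramethyl-4-oxodecahydronaphthalen-1-yl]methyl}-4,5-bis(tert-butyldimethylsilyloxy)benzoate
Product: 13 methyl 3-{[(1S,4aS,8aR)-2,5,5,8a-tetramethyl-4-oxo-1,4,4a,5,6,7,8,8a-octahydronaphthalen-1-yl]methyl}-4,5-bis(tert-butyldimethylsilyloxy)benzoate, via silyl enol ether 12 (not isolated)
Conditions: LiN(i-Pr)2 (1.2 equiv), Me3SiCl (in situ), THF, −78 °C; then Pd(OAc)2 (1.1 equiv), MeCN, rt
Reagents that add atoms: none
Why: Saegusa–Ito oxidation: kinetic deprotonation should take the C7 methylene and not the buried tertiary C5–H, and the palladium enolate, which can reach C7 on the β face cis to H8, loses H8 by syn β-hydride elimination to give the 7-en-6-one and erase the C8 stereocentre.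

Step 8
Reactants: 13 methyl 3-{[(1S,4aS,8aR)-2,5,5,8a-tetramethyl-4-oxo-1,4,4a,5,6,7,8,8a-octahydronaphthalen-1-yl]methyl}-4,5-bis(tert-butyldimethylsilyloxy)benzoate
Product: 14 methyl 3-{[(1S,4R,4aS,8aR)-4-hydroxy-2,5,5,8a-tetramethyl-1,4,4a,5,6,7,8,8a-octahydronaphthalen-1-yl]methyl}-4,5-bis(tert-butyldimethylsilyloxy)benzoate
Conditions: NaBH4, CeCl3·7H2O, MeOH–THF, −40 °C
Reagents that add atoms: none
Why: Luche 1,2-reduction of the enone should deliver hydride from the α face, the β face being screened by the axial C10 and C4 methyls, to give the 6β-alcohol, whose configuration is of no consequence.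

Step 9
Reactants: 14 methyl 3-{[(1S,4R,4aS,8aR)-4-hydroxy-2,5,5,8a-tetramethyl-1,4,4a,5,6,7,8,8a-octahydronaphthalen-1-yl]methyl}-4,5-bis(tert-butyldimethylsilyloxy)benzoate
Product: 15 methyl 3-{[(1S,4aS,8aS)-2,5,5,8a-tetramethyl-1,4,4a,5,6,7,8,8a-octahydronaphthalen-1-yl]methyl}-4,5-bis(tert-butyldimethylsilyloxy)benzoate
Conditions: Et3SiH (5 equiv), BF3·OEt2 (1.5 equiv), CH2Cl2, −78 °C; then Et3N
Reagents that add atoms: none
Why: Ionic hydrogenation: the axial allylic alcohol ionises to the C6–C7–C8 allyl cation, and the silane should deliver hydride to the less hindered secondary terminus C6, leaving the trisubstituted C7=C8 alkene; with both phenols silylated, no oxygen can trap a C8 cation as a chromane.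

Step 10
Reactants: 15 methyl 3-{[(1S,4aS,8aS)-2,5,5,8a-tetramethyl-1,4,4a,5,6,7,8,8a-octahydronaphthalen-1-yl]methyl}-4,5-bis(tert-butyldimethylsilyloxy)benzoate
Product: 16 methyl 3,4-dihydroxy-5-{[(1S,4aS,8aS)-2,5,5,8a-tetramethyl-1,4,4a,5,6,7,8,8a-octahydronaphthalen-1-yl]methyl}benzoate (CNP0193946.2)
Conditions: Bu4NF (2.5 equiv), AcOH (3 equiv), THF, 0 °C, under argon
Reagents that add atoms: none
Why: Buffered fluoride desilylation of the aryl silyl ethers should free the catechol without acid, so the C7=C8 alkene cannot be protonated and cyclise onto the neighbouring phenol, and the methyl ester is untouched.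

**Compound list**

1 | β-damascone, (E)-1-(2,6,6-trimethylcyclohex-1-en-1-yl)but-2-en-1-one | C/C=C/C(=O)C1=C(C)CCCC1(C)C | starting material
2 | methyl 3-bromo-4-hydroxy-5-methoxybenzoate | COC(=O)c1cc(OC)c(O)c(Br)c1 | starting material
3 | methyl 3-bromo-4,5-dihydroxybenzoate | COC(=O)c1cc(O)c(O)c(Br)c1 | intermediate
4 | methyl 3-bromo-4,5-bis(tert-butyldimethylsilyloxy)benzoate | COC(=O)c1cc(O[Si](C)(C)C(C)(C)C)c(O[Si](C)(C)C(C)(C)C)c(Br)c1 | intermediate
5 | methyl 4,5-bis(tert-butyldimethylsilyloxy)-3-(1-ethoxyvinyl)benzoate | COC(=O)c1cc(O[Si](C)(C)C(C)(C)C)c(O[Si](C)(C)C(C)(C)C)c(C(=C)OCC)c1 | intermediate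
6 | methyl 3-acetyl-4,5-bis(tert-butyldimethylsilyloxy)benzoate | COC(=O)c1cc(O[Si](C)(C)C(C)(C)C)c(O[Si](C)(C)C(C)(C)C)c(C(C)=O)c1 | intermediate
7 | methyl 3,4-bis(tert-butyldimethylsilyloxy)-5-[1-(trimethylsilyloxy)vinyl]benzoate | COC(=O)c1cc(O[Si](C)(C)C(C)(C)C)c(O[Si](C)(C)C(C)(C)C)c(C(=C)O[Si](C)(C)C)c1 | intermediate
8 | methyl 3,4-bis(tert-butyldimethylsilyloxy)-5-[(3S,4Z)-3-methyl-5-(2,6,6-trimethylcyclohex-1-en-1-yl)-5-(trimethylsilyloxy)pent-4-enoyl]benzoate (Z geometry as expected from the s-cis enone; it is lost in the ring closure) | COC(=O)c1cc(O[Si](C)(C)C(C)(C)C)c(O[Si](C)(C)C(C)(C)C)c(C(=O)C[C@H](C)/C=C(\O[Si](C)(C)C)C2=C(C)CCCC2(C)C)c1 | intermediate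
9 | methyl 3,4-bis(tert-butyldimethylsilyloxy)-5-{[(1S,2R,8aR)-2,5,5,8a-tetramethyl-4-(trimethylsilyloxy)-1,2,3,5,6,7,8,8a-octahydronaphthalen-1-yl]carbonyl}benzoate | COC(=O)c1cc(O[Si](C)(C)C(C)(C)C)c(O[Si](C)(C)C(C)(C)C)c(C(=O)[C@H]2[C@H](C)CC(O[Si](C)(C)C)=C3C(C)(C)CCC[C@]23C)c1 | intermediate
10 | methyl 3-{[(1S,2R,4aS,8aR)-2,5,5,8a-tetramethyl-4-oxodecahydronaphthalen-1-yl]carbonyl}-4,5-bis(tert-butyldimethylsilyloxy)benzoate (trans-fused; 8α-methyl, 9β-aroyl, 5α-H, 10β-methyl) | COC(=O)c1cc(O[Si](C)(C)C(C)(C)C)c(O[Si](C)(C)C(C)(C)C)c(C(=O)[C@H]2[C@H](C)CC(=O)[C@H]3C(C)(C)CCC[C@]23C)c1 | intermediate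
11 | methyl 3-{[(1S,2R,4aS,8aR)-2,5,5,8a-tetramethyl-4-oxodecahydronaphthalen-1-yl]methyl}-4,5-bis(tert-butyldimethylsilyloxy)benzoate | COC(=O)c1cc(O[Si](C)(C)C(C)(C)C)c(O[Si](C)(C)C(C)(C)C)c(C[C@H]2[C@H](C)CC(=O)[C@H]3C(C)(C)CCC[C@]23C)c1 | intermediate
12 | methyl 3-{[(1S,2S,4aS,8aR)-2,5,5,8a-tetramethyl-4-(trimethylsilyloxy)-1,2,4a,5,6,7,8,8a-octahydronaphthalen-1-yl]methyl}-4,5-bis(tert-butyldimethylsilyloxy)benzoate (C6=C7 silyl enol ether of 11) | COC(=O)c1cc(O[Si](C)(C)C(C)(C)C)c(O[Si](C)(C)C(C)(C)C)c(C[C@H]2[C@H](C)C=C(O[Si](C)(C)C)[C@H]3C(C)(C)CCC[C@]23C)c1 | intermediate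
13 | methyl 3-{[(1S,4aS,8aR)-2,5,5,8a-tetramethyl-4-oxo-1,4,4a,5,6,7,8,8a-octahydronaphthalen-1-yl]methyl}-4,5-bis(tert-butyldimethylsilyloxy)benzoate | COC(=O)c1cc(O[Si](C)(C)C(C)(C)C)c(O[Si](C)(C)C(C)(C)C)c(C[C@H]2C(C)=CC(=O)[C@H]3C(C)(C)CCC[C@]23C)c1 | intermediate
14 | methyl 3-{[(1S,4R,4aS,8aR)-4-hydroxy-2,5,5,8a-tetramethyl-1,4,4a,5,6,7,8,8a-octahydronaphthalen-1-yl]methyl}-4,5-bis(tert-butyldimethylsilyloxy)benzoate (6β-alcohol) | COC(=O)c1cc(O[Si](C)(C)C(C)(C)C)c(O[Si](C)(C)C(C)(C)C)c(C[C@H]2C(C)=C[C@@H](O)[C@H]3C(C)(C)CCC[C@]23C)c1 | intermediate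
15 | methyl 3-{[(1S,4aS,8aS)-2,5,5,8a-tetramethyl-1,4,4a,5,6,7,8,8a-octahydronaphthalen-1-yl]methyl}-4,5-bis(tert-butyldimethylsilyloxy)benzoate | COC(=O)c1cc(O[Si](C)(C)C(C)(C)C)c(O[Si](C)(C)C(C)(C)C)c(C[C@H]2C(C)=CC[C@H]3C(C)(C)CCC[C@]23C)c1 | intermediate
16 | methyl 3,4-dihydroxy-5-{[(1S,4aS,8aS)-2,5,5,8a-tetramethyl-1,4,4a,5,6,7,8,8a-octahydronaphthalen-1-yl]methyl}benzoate | COC(=O)c1cc(O)c(O)c(C[C@H]2C(C)=CC[C@H]3C(C)(C)CCC[C@]23C)c1 | target

**Step count**

Total: 10 steps. Longest linear sequence: 10 steps (2 → 16); β-damascone 1 enters at step 5.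

**Steps most likely to fail, with fallbacks**

1. Step 5. The sequence may stall after the first conjugate addition, because the twisted C10 may not accept the enol ether. The first addition may also show poor enantiofacial selectivity, or the aryl silyl ethers may be lost to the superacid. The fallback uses known chemistry only and sets out from aryl bromide 4. Commercial (−)-drimenol, OC[C@H]1C(C)=CC[C@H]2C(C)(C)CCC[C@]12C, is converted with I2, PPh3 and imidazole in toluene into 11-iododrim-7-ene F1. Zinc insertion (Zn dust, LiCl, THF, 40 °C) gives the drimenylzinc iodide F2. Negishi coupling of F2 with 4 (Pd(OAc)2, 2-dicyclohexylphosphino-2',6'-dimethoxybiphenyl, THF, 50 °C) tolerates the ester and gives 15. The route is rejoined at 15, before step 10.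

2. Step 9. Hydride may be captured at the tertiary terminus C8 instead of C6, the allyl cation may lose a proton to give dienes, or the product alkene may be protonated and reduced further. The fallback sets out from 14. The alcohol is converted with KN(SiMe3)2 and ClCO2Me (THF, −78 °C) into the allylic methyl carbonate F3. Reduction with Pd(PPh3)4 (5 mol %) and NaBH4 in THF at rt follows: zerovalent palladium ionises the 6β-carbonate from the open α face, and hydride is delivered to the less substituted terminus C6. This gives 15 under neutral conditions, and the route is rejoined at 15.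

3. Step 6. Hydrogenolysis of the hindered aryl ketone may not start, or may stop at the benzylic alcohol. The fallback sets out from 10. Ionic hydrogenation (Et3SiH, CF3CO2H, CH2Cl2, rt) reduces the aryl ketone to the methylene group through the benzylic cation, which the ortho silyloxy group stabilises. Any C6 ketone reduced at the same time is obtained, after bicarbonate work-up, as the 6β-alcohol F4. Dess–Martin periodinane (CH2Cl2, NaHCO3) returns F4 to ketone 11, where the route is rejoined.

**Further compounds**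

F1 | step 5 | (1S,4aS,8aS)-1-(iodomethyl)-2,5,5,8a-tetramethyl-1,4,4a,5,6,7,8,8a-octahydronaphthalene (11-iododrim-7-ene) | IC[C@H]1C(C)=CC[C@H]2C(C)(C)CCC[C@]12C
F2 | step 5 | {[(1S,4aS,8aS)-2,5,5,8a-tetramethyl-1,4,4a,5,6,7,8,8a-octahydronaphthalen-1-yl]methyl}zinc iodide | I[Zn]C[C@H]1C(C)=CC[C@H]2C(C)(C)CCC[C@]12C
F3 | step 9 | methyl 3-{[(1S,4R,4aS,8aR)-4-[(methoxycarbonyl)oxy]-2,5,5,8a-tetramethyl-1,4,4a,5,6,7,8,8a-octahydronaphthalen-1-yl]methyl}-4,5-bis(tert-butyldimethylsilyloxy)benzoate | COC(=O)c1cc(O[Si](C)(C)C(C)(C)C)c(O[Si](C)(C)C(C)(C)C)c(C[C@H]2C(C)=C[C@@H](OC(=O)OC)[C@H]3C(C)(C)CCC[C@]23C)c1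
F4 | step 6 | methyl 3-{[(1S,2R,4R,4aS,8aR)-4-hydroxy-2,5,5,8a-tetramethyldecahydronaphthalen-1-yl]methyl}-4,5-bis(tert-butyldimethylsilyloxy)benzoate | COC(=O)c1cc(O[Si](C)(C)C(C)(C)C)c(O[Si](C)(C)C(C)(C)C)c(C[C@H]2[C@H](C)C[C@@H](O)[C@H]3C(C)(C)CCC[C@]23C)c1
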